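## Structural features

Stenosporic acid is a depside: two benzene rings joined by one aryl ester. Ring A is a 2-hydroxy-4-methoxy-6-propylbenzoyl unit, and its carbonyl is bound to O-4 of ring B, a 2-hydroxy-6-pentylbenzoic acid. There is no stereocentre, so no two stereocentres stand next to each other and the whole problem is one of regiochemistry. The fragile parts are three. The aryl ester is cleaved by bases and nucleophiles and can transfer its acyl group. The ortho-hydroxybenzoic acid of ring B decarboxylates under heat or strong acid. The single methyl ether must survive while other O-substituents are removed. The real difficulty is to tell four phenolic oxygens apart and to place carboxyl, hydroxyl and pentyl on three neighbouring carbons of ring B. The key step uses the fact that C3 to C6 of ring B, with the pentyl group on C6 and the ester oxygen on C4, are already present as C3 to C6 of 4-hydroxy-6-pentyl-2-pyrone. Only C1 with its carboxyl and C2 with its oxygen are missing, and these two carbons correspond to an alkyne at the right oxidation level.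

## Logic of the disconnections

22 is traced to 21 by putting a methyl group back on O-2 of ring B (forward: cleavage of one O–CH3 bond). The cut is made there because the C2 oxygen comes from the alkyne as a methyl ether, the only ynol ether that tolerates heat. Nothing is gained in skeleton, but the key step is freed from a labile group. The forward step must cleave only the methyl ether that can chelate with the neighbouring carboxyl, and must spare the ring A methoxy and the aryl ester.

21 is traced to 20 by putting back two benzyl groups, one on the ring B carboxyl and one on O-2 of ring A (forward: cleavage of two O–CH2Ph bonds). Both fall in one neutral hydrogenolysis, so the ring A phenol needs no Lewis acid. The forward step must leave the aryl ester and both arenes untouched.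

20 is cut at C1–C6 and C2–C3 of ring B. Reinserting a CO2 bridge between C3 and C6 gives 19, which opens to 12 and 18. This is the main simplification: ring B, its full substitution pattern and its aromatic oxidation level come from two achiral pieces, and the depside ester is carried through unchanged. The forward step must join the components in one orientation only and must run at a temperature that the ester groups and the ynol ether survive.

12 is cut at the acyl C–O bond between the ring A carbonyl and O-4 of the pyrone, giving 6 (activated as 11) and 10. The two halves are then independent and of similar size. The forward step must acylate the pyrone on oxygen and not on C3.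

10 is cut between the first and second carbon of the pentyl chain, giving 7 and 8 through dianion 9. This reduces the pyrone to a bulk chemical. The forward step must alkylate the carbanion at the methyl group and not the oxygen or C3.

6 is traced through 5, 4 and 3 to 1 (through 2) by an oxidation-level change, an O–benzyl cut, an O–methyl cut and an aryl–CHO cut. The formyl group is put in first because its hydrogen bond to the neighbouring phenol tells the two oxygens of 1 apart. The forward steps must formylate beside the propyl group and methylate only the free para-hydroxyl.

18 is cut at the bond between the alkyne and the ester carbon, giving 15 (as its anion 17) and 16. 15 is traced to 13 through 14 by two eliminations. The forward steps must keep the volatile ynol ether cold and must prevent a second addition of 17 to the product.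

## Other disconnections considered

Alternative 1: The cut is the C1–C6 bond of ring A. It unfolds ring A into a linear 3,5,7-trioxodecanoyl chain held as an ester on O-4 of ring B, benzyl 2-hydroxy-6-pentyl-4-[(3,5,7-trioxodecanoyl)oxy]benzoate A2. In the forward step a mild base would enolize the C2 methylene, which would add to the C7 ketone. Loss of water would then give the aromatic triol benzyl 4-[(2,4-dihydroxy-6-propylbenzoyl)oxy]-2-hydroxy-6-pentylbenzoate A1. Selective methylation of the ring A 4-hydroxyl and hydrogenolysis would follow.

- In its favour: it copies the polyketide folding, runs near room temperature, needs no unproven cycloaddition, and gives ring A with the right carbon pattern from an open chain. The methylation is plausible because the other two phenols are hydrogen-bonded to carbonyl groups.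
- Against it: A2 carries a good leaving group (the ring B phenoxide) on a 3,5-dioxo ester. Closure of the C5 enol oxygen on the ester carbonyl to a 4-hydroxy-2-pyrone, or Claisen closure from C6, would expel ring B and destroy the depside bond that the route depends on. A2 is also hard to assemble and to handle.
- Comparison: on mildness of conditions this alternative is the better one, and its ring-forming reaction type is established, which the chosen key step is not. On structure it is weaker, because the ring A oxygens are not differentiated when the ring forms, whereas 4 and 5 fix them before any sensitive bond exists. On step economy it is at best the equal of the chosen plan, and only if A2 can be made in a few steps.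

Alternative 2: The cuts are C1–C2 and C5–C6 of ring B. The diene is 5-[(tert-butyldimethylsilyl)oxy]-3,3-dimethylcyclohexa-1,5-dien-1-yl 2-(benzyloxy)-4-methoxy-6-propylbenzoate A4 and the dienophile is benzyl oct-2-ynoate A5. Cycloaddition would give a bicyclo[2.2.2]octadiene, which would lose its gem-dimethyl two-carbon bridge as a volatile alkene (Alder–Rickert). The product would be benzyl 4-{[2-(benzyloxy)-4-methoxy-6-propylbenzoyl]oxy}-2-[(tert-butyldimethylsilyl)oxy]-6-pentylbenzoate A3.

- In its favour: benzannulation of 1,3-dioxygenated cyclohexadienes with acetylenic esters is an established reaction type. The unsubstituted diene terminus is the nucleophilic one and should bond to the pentyl-bearing alkyne carbon, so the regiochemistry is matched. O-2 of ring B arrives as a silyl ether, so the end game would be fluoride and hydrogenolysis with no demethylation.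
- Against it: A5 is a beta-alkyl ynoate and a slow dienophile, so the temperature would be no lower than in the chosen plan. A4 must be made by O-functionalization of a cross-conjugated dienolate with a hindered aroyl group, is sensitive to moisture, and can transfer its acyl group.
- Comparison: on precedent and on the end game this alternative is the better one. On mechanism the two are equal in kind, since each forms a bridged adduct that extrudes a small molecule. On step economy they are about equal. The chosen plan is stronger only in that 12 is an ordinary, storable enol ester and its diene is part of a stable heterocycle.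

Alternative 3: The cuts are C1–C2 and C5–C6 of ring A. The dienophile is the ring B ester benzyl 4-(hex-2-ynoyloxy)-2-hydroxy-6-pentylbenzoate A8 and the diene is 1,3-dimethoxy-1-(trimethylsilyloxy)buta-1,3-diene A7. The CH2 terminus of A7 would bond to the propyl-bearing alkyne carbon and the ketene acetal carbon to the carbon beside the ester. Elimination of the acetal methoxy group would aromatize the ring, and work-up would free the 2-hydroxyl. The product would be benzyl 2-hydroxy-4-[(2-hydroxy-4-methoxy-6-propylbenzoyl)oxy]-6-pentylbenzoate A6, one hydrogenolysis from the target.

- In its favour: it is the shortest plan. The diene itself differentiates the 2-hydroxyl from the 4-methoxy of ring A, and no protecting group has to be removed under Lewis acid.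
- Against it: beta-alkyl ynoates react slowly even with such electron-rich dienes. A7 is thermally and hydrolytically labile, and the free phenol of A8 would consume it. The ketene acetal could also attack the activated aryl ester carbonyl or stop at an open-chain conjugate adduct.
- Comparison: on step economy and on the end game this alternative is clearly the better one, and its reaction type is known for simpler ynoates, so on precedent it is also better. The chosen plan is its equal on regiochemical logic. The chosen plan is stronger in that every step outside the key step is classical and robust, and neither component of the key step carries a free phenol.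

Key step: step 9

Remark on the chemistry: ring A O-2 is carried as a benzyl ether, and the end game runs as hydrogenolysis followed by BCl3, so that only one chelation-directed demethylation is needed. All isolated compounds are achiral and the bridged intermediate 19 is racemic. Olivetolic acid, used only in one fallback, is assumed to be purchasable.

## Route

Step 1
Reactants: 1 5-propylresorcinol (divarinol)
Product: 3 2,4-dihydroxy-6-propylbenzaldehyde, via aryl iminium chloride 2 (not isolated)
Conditions: POCl3, DMF, 0 °C → rt; then H2O, 50 °C
Reagents that add atoms: N,N-dimethylformamide, CN(C)C=O (formyl carbon; carbon and nitrogen of 2); water, O (carbonyl oxygen); phosphoryl chloride, O=P(Cl)(Cl)Cl (chloride of intermediate 2 only)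
Why: Vilsmeier–Haack formylation; the chloroiminium ion should attack the resorcinol para to one hydroxyl and ortho to the other, beside the propyl group, the usual site for 5-alkylresorcinols, and water hydrolyses iminium 2 to the aldehyde.

Step 2
Reactants: 3 2,4-dihydroxy-6-propylbenzaldehyde
Product: 4 2-hydroxy-4-methoxy-6-propylbenzaldehyde
Conditions: MeI (1.05 equiv), K2CO3 (1.1 equiv), acetone, rt
Reagents that add atoms: iodomethane, CI
Why: Williamson ether synthesis; the 4-hydroxyl is the more acidic and the free one, while the 2-hydroxyl is held in a hydrogen bond to the formyl group, so a limited amount of MeI should methylate O-4 only.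

Step 3
Reactants: 4 2-hydroxy-4-methoxy-6-propylbenzaldehyde
Product: 5 2-(benzyloxy)-4-methoxy-6-propylbenzaldehyde
Conditions: BnBr, K2CO3, DMF, 60 °C
Reagents that add atoms: benzyl bromide, BrCc1ccccc1
Why: Williamson ether synthesis under more forcing conditions; the chelated phenol is the only nucleophile left.

Step 4
Reactants: 5 2-(benzyloxy)-4-methoxy-6-propylbenzaldehyde
Product: 6 2-(benzyloxy)-4-methoxy-6-propylbenzoic acid
Conditions: NaClO2, NaH2PO4, 2-methyl-2-butene, t-BuOH–THF–H2O, 0 °C → rt
Reagents that add atoms: sodium chlorite, [Na+].[O-]Cl=O
Why: Pinnick oxidation; chlorous acid oxidizes the hindered aldehyde without touching the benzyl ether, and the alkene scavenger removes HOCl before it can chlorinate the electron-rich ring.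

Step 5
Reactants: 7 4-hydroxy-6-methyl-2H-pyran-2-one; 8 1-iodobutane
Product: 10 4-hydroxy-6-pentyl-2H-pyran-2-one, via dilithio dianion 9 (not isolated)
Conditions: LiN(iPr)2 (2.3 equiv), THF–DMPU, −78 °C; then 8, −78 → −20 °C; aq HCl
Reagents that add atoms: lithium diisopropylamide, [Li+].CC(C)[N-]C(C)C (lithium of intermediate 9 only)
Why: Dianion alkylation; the first equivalent of base forms the pyronate and the second removes a proton from the C6 methyl group, and the resulting carbanion, the more reactive site of 9, should take up the primary iodide by SN2.

Step 6
Reactants: 6 2-(benzyloxy)-4-methoxy-6-propylbenzoic acid; 10 4-hydroxy-6-pentyl-2H-pyran-2-one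
Product: 12 2-oxo-6-pentyl-2H-pyran-4-yl 2-(benzyloxy)-4-methoxy-6-propylbenzoate, via acid chloride 11 (not isolated)
Conditions: (COCl)2, DMF (cat.), CH2Cl2, 0 °C → rt, evaporate; then 10, Et3N, CH2Cl2, −20 °C → rt
Reagents that add atoms: oxalyl chloride, ClC(=O)C(=O)Cl (chlorine of intermediate 11 only)
Why: Acid chloride formation followed by O-acylation of the acidic vinylogous carboxylic acid; the triethylammonium pyronate should react on oxygen with the hard acyl chloride, and no nucleophilic catalyst is added, so that migration of the acyl group to C3 is not triggered.

Step 7
Reactants: 13 chloroacetaldehyde dimethyl acetal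
Product: 15 methoxyacetylene (kept as a cold THF solution), via sodium methoxyacetylide 14 (not isolated)
Conditions: NaNH2 (3 equiv), liquid NH3, −33 °C; then cold aq NaCl, −70 °C → warm, distil into THF at −78 °C
Reagents that add atoms: sodium amide, [Na+].[NH2-] (sodium of intermediate 14 only)
Why: Double elimination; amide removes methanol and then HCl from the chloroacetal, the third equivalent holds the alkyne as its sodium salt, and cold aqueous quenching releases the low-boiling ynol ether.

Step 8
Reactants: 15 methoxyacetylene; 16 benzyl chloroformate
Product: 18 benzyl 3-methoxyprop-2-ynoate, via lithium methoxyacetylide 17 (not isolated)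
Conditions: n-BuLi, THF, −78 °C; then cannulate into 16 (1.5 equiv), THF, −78 °C
Reagents that add atoms: n-butyllithium, [Li]CCCC (lithium of intermediate 17 only)
Why: Acylation of a lithium acetylide with a chloroformate; inverse addition keeps the electrophile in excess so that 17 does not add a second time to the product.

Step 9
Reactants: 12 2-oxo-6-pentyl-2H-pyran-4-yl 2-(benzyloxy)-4-methoxy-6-propylbenzoate; 18 benzyl 3-methoxyprop-2-ynoate
Product: 20 benzyl 4-{[2-(benzyloxy)-4-methoxy-6-propylbenzoyl]oxy}-2-methoxy-6-pentylbenzoate, via bicyclic lactone 19 (not isolated)
Conditions: 18 (3–4 equiv, in portions), BHT (cat.), 1,2-dichlorobenzene, sealed tube, 160–180 °C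
Reagents that add atoms: none
Why: Proposed new method: the diene of pyrone 12 (C3=C4–C5=C6) should add alkyne 18 in a thermal, probably asynchronous [4+2] cycloaddition in which the nucleophilic pyrone C3 bonds to the methoxy-bearing, oxocarbenium-like alkyne carbon and the electrophilic C6 bonds to the ester-bearing carbon, giving the 2-oxabicyclo[2.2.2]octa-5,7-dien-3-one 19; a retro-[4+2] then expels CO2 and gives the benzene ring of 20 without an oxidation step, because the dienophile is an alkyne. The closest known reaction type is the Diels–Alder and retro-Diels–Alder benzannulation of 4-alkoxy-6-alkyl-2-pyrones with acetylenic esters; a 3-alkoxypropiolate partner and a 4-acyloxy pyrone go beyond it. Ring B is closed by an intermolecular cycloaddition that forms C2–C3 and C1–C6 together, so no chain cyclization and no choice of ring size is involved. The two bridgehead stereocentres of 19 are transient and racemic and vanish on aromatization, so there is nothing to control. The step needs regioselectivity, which the matched polarity of the two components should secure, since the reverse orientation would join two nucleophilic termini. It also needs chemoselectivity over acyl migration on the pyrone, which the absence of nucleophilic catalysts and the two ortho substituents that shield the aroyl carbonyl should secure. The methyl ynol ether has no beta hydrogen and cannot fragment to a ketene by a retro-ene path, which is why methyl and no larger alkyl group sits on the alkyne oxygen. The benzyl ether, the benzyl ester and the aryl ester should be thermally inert at this temperature.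

Step 10
Reactants: 20 benzyl 4-{[2-(benzyloxy)-4-methoxy-6-propylbenzoyl]oxy}-2-methoxy-6-pentylbenzoate
Product: 21 4-[(2-hydroxy-4-methoxy-6-propylbenzoyl)oxy]-2-methoxy-6-pentylbenzoic acid
Conditions: H2 (1 atm), 10% Pd/C, EtOAc, rt
Reagents that add atoms: none
Why: Catalytic hydrogenolysis of a benzyl ester and an aryl benzyl ether; the aryl ester, the methyl ethers and the arenes are inert under these neutral conditions.

Step 11
Reactants: 21 4-[(2-hydroxy-4-methoxy-6-propylbenzoyl)oxy]-2-methoxy-6-pentylbenzoic acid
Product: 22 stenosporic acid, 2-hydroxy-4-[(2-hydroxy-4-methoxy-6-propylbenzoyl)oxy]-6-pentylbenzoic acid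
Conditions: BCl3 (4 equiv), CH2Cl2, −78 → 0 °C; then ice-water
Reagents that add atoms: none
Why: Chelation-directed demethylation with BCl3; the carboxyl group binds boron and the ortho methoxy oxygen completes a six-membered chelate, so chloride removes that methyl group, while the ring A methoxy para to its carbonyl cannot chelate. The ring A phenol and the ester carbonyl form their own boron chelate, which is hydrolysed on work-up.

## Compound list

1 | 5-propylresorcinol (divarinol) | CCCc1cc(O)cc(O)c1 | starting material
2 | [(2,4-dihydroxy-6-propylphenyl)methylidene]dimethyliminium chloride | CCCc1cc(O)cc(O)c1C=[N+](C)C.[Cl-] | intermediate (not isolated)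
3 | 2,4-dihydroxy-6-propylbenzaldehyde | CCCc1cc(O)cc(O)c1C=O | intermediate
4 | 2-hydroxy-4-methoxy-6-propylbenzaldehyde | CCCc1cc(OC)cc(O)c1C=O | intermediate
5 | 2-(benzyloxy)-4-methoxy-6-propylbenzaldehyde | CCCc1cc(OC)cc(OCc2ccccc2)c1C=O | intermediate
6 | 2-(benzyloxy)-4-methoxy-6-propylbenzoic acid | CCCc1cc(OC)cc(OCc2ccccc2)c1C(=O)O | intermediate
7 | 4-hydroxy-6-methyl-2H-pyran-2-one | CC1=CC(O)=CC(=O)O1 | starting material
8 | 1-iodobutane | CCCCI | starting material
9 | dilithium salt of the dianion of 7 (O-4 and C6 methyl) | [Li+].[Li+].[CH2-]C1=CC([O-])=CC(=O)O1 | intermediate (not isolated)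
10 | 4-hydroxy-6-pentyl-2H-pyran-2-one | CCCCCC1=CC(O)=CC(=O)O1 | intermediate
11 | 2-(benzyloxy)-4-methoxy-6-propylbenzoyl chloride | CCCc1cc(OC)cc(OCc2ccccc2)c1C(=O)Cl | intermediate (not isolated)
12 | 2-oxo-6-pentyl-2H-pyran-4-yl 2-(benzyloxy)-4-methoxy-6-propylbenzoate | CCCCCC1=CC(OC(=O)c2c(OCc3ccccc3)cc(OC)cc2CCC)=CC(=O)O1 | intermediate
13 | chloroacetaldehyde dimethyl acetal | COC(CCl)OC | starting material
14 | sodium methoxyacetylide | [Na+].[C-]#COC | intermediate (not isolated)
15 | methoxyacetylene | COC#C | intermediate
16 | benzyl chloroformate | ClC(=O)OCc1ccccc1 | starting material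
17 | lithium methoxyacetylide | [Li+].[C-]#COC | intermediate (not isolated)
18 | benzyl 3-methoxyprop-2-ynoate | COC#CC(=O)OCc1ccccc1 | intermediate
19 | benzyl 8-{[2-(benzyloxy)-4-methoxy-6-propylbenzoyl]oxy}-5-methoxy-3-oxo-1-pentyl-2-oxabicyclo[2.2.2]octa-5,7-diene-6-carboxylate (racemic; bridgehead configuration fixed by the bicycle) | CCCCCC12OC(=O)C(C(OC)=C1C(=O)OCc1ccccc1)C(OC(=O)c1c(OCc3ccccc3)cc(OC)cc1CCC)=C2 | intermediate (not isolated)
20 | benzyl 4-{[2-(benzyloxy)-4-methoxy-6-propylbenzoyl]oxy}-2-methoxy-6-pentylbenzoate | CCCCCc1cc(OC(=O)c2c(OCc3ccccc3)cc(OC)cc2CCC)cc(OC)c1C(=O)OCc1ccccc1 | intermediate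
21 | 4-[(2-hydroxy-4-methoxy-6-propylbenzoyl)oxy]-2-methoxy-6-pentylbenzoic acid | CCCCCc1cc(OC(=O)c2c(O)cc(OC)cc2CCC)cc(OC)c1C(=O)O | intermediate
22 | stenosporic acid | CCCCCc1cc(OC(=O)c2c(O)cc(OC)cc2CCC)cc(O)c1C(=O)O | target

## Step count and least certain steps

Total step count: 11. Longest linear sequence: 8 steps (steps 1, 2, 3, 4, 6, 9, 10, 11).

Step 9 (key step). The most likely failure is that no cycloaddition takes place at a temperature the components survive, because the acyloxy group lowers the donor strength of the diene and the methoxy group lowers the acceptor strength of the alkyne. Competing processes are thermal oligomerization of the ynol ether and migration of the aroyl group from O-4 to C3 of the pyrone. The fallback gives up the ring construction and makes the depside bond by classical esterification. It sets out from acid chloride 11 (made from 6 as in step 6) and returns at 22. Olivetolic acid F1 (2,4-dihydroxy-6-pentylbenzoic acid, bought) is benzylated on the carboxylate only (BnBr, KHCO3, DMF, rt) to benzyl 2,4-dihydroxy-6-pentylbenzoate F2. Its 4-hydroxyl, the only phenol not held in a hydrogen bond to the ester carbonyl, is acylated with 11 (K2CO3, acetone) to benzyl 4-{[2-(benzyloxy)-4-methoxy-6-propylbenzoyl]oxy}-2-hydroxy-6-pentylbenzoate F3. Hydrogenolysis (H2, 10% Pd/C, EtOAc) then removes both benzyl groups and gives 22 directly, with no methyl ether to cleave.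

Step 6. The hindered acid chloride may react slowly, and the ambident pyronate may be acylated at C3, or the O-acyl product may rearrange to the C3 ketone during the reaction. The fallback keeps the same ring construction but makes the depside bond afterwards on an ordinary phenol. It sets out from 10 and returns at 20. 10 is silylated (t-BuMe2SiCl, imidazole, DMF) to 4-[(tert-butyldimethylsilyl)oxy]-6-pentyl-2H-pyran-2-one F4. F4 and 18 are heated as in step 9 and should give, through benzyl 8-[(tert-butyldimethylsilyl)oxy]-5-methoxy-3-oxo-1-pentyl-2-oxabicyclo[2.2.2]octa-5,7-diene-6-carboxylate F5 (not isolated), benzyl 4-[(tert-butyldimethylsilyl)oxy]-2-methoxy-6-pentylbenzoate F6. Bu4NF with AcOH in THF frees benzyl 4-hydroxy-2-methoxy-6-pentylbenzoate F7, which is acylated with 11 (Et3N, DMAP, CH2Cl2) to 20. This fallback inherits the uncertainty of the cycloaddition, but with a more electron-rich diene that is closer to the known cases.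

Step 8. The acetylide may add a second time to the newly formed ynoate, and the push–pull alkyne may be hydrated or take up nucleophiles during work-up. The fallback forms the C–C bond with an electrophile that cannot react twice. It sets out from 15 and returns at 18. 15 is lithiated to 17 as before and quenched with dry CO2 to lithium 3-methoxyprop-2-ynoate F8. Without acidification the salt is alkylated on oxygen with benzyl bromide in DMF to give 18.

Step 11. Over-reaction may cleave the non-chelated ring A methyl ether or the aryl ester, the reaction may stop short, and the product acid may decarboxylate during acidic work-up. The fallback moves the Lewis acid step ahead of the unmasking of the acid, so that the last step is neutral. It sets out from 20 and returns at 22. 20 is treated with BCl3 and pentamethylbenzene (CH2Cl2, −78 → −20 °C), which should remove the ring A benzyl ether and the chelated ring B methyl ether and give benzyl 2-hydroxy-4-[(2-hydroxy-4-methoxy-6-propylbenzoyl)oxy]-6-pentylbenzoate F9. Hydrogenolysis of the benzyl ester (H2, 10% Pd/C, EtOAc) then gives 22.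

## Further compounds

F1 | step 9 | olivetolic acid, 2,4-dihydroxy-6-pentylbenzoic acid (bought) | CCCCCc1cc(O)cc(O)c1C(=O)O
F2 | step 9 | benzyl 2,4-dihydroxy-6-pentylbenzoate | CCCCCc1cc(O)cc(O)c1C(=O)OCc1ccccc1
F3 | step 9 | benzyl 4-{[2-(benzyloxy)-4-methoxy-6-propylbenzoyl]oxy}-2-hydroxy-6-pentylbenzoate | CCCCCc1cc(OC(=O)c2c(OCc3ccccc3)cc(OC)cc2CCC)cc(O)c1C(=O)OCc1ccccc1
F4 | step 6 | 4-[(tert-butyldimethylsilyl)oxy]-6-pentyl-2H-pyran-2-one | CCCCCC1=CC(O[Si](C)(C)C(C)(C)C)=CC(=O)O1
F5 | step 6 | benzyl 8-[(tert-butyldimethylsilyl)oxy]-5-methoxy-3-oxo-1-pentyl-2-oxabicyclo[2.2.2]octa-5,7-diene-6-carboxylate (racemic, not isolated) | CCCCCC12OC(=O)C(C(OC)=C1C(=O)OCc1ccccc1)C(O[Si](C)(C)C(C)(C)C)=C2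
F6 | step 6 | benzyl 4-[(tert-butyldimethylsilyl)oxy]-2-methoxy-6-pentylbenzoate | CCCCCc1cc(O[Si](C)(C)C(C)(C)C)cc(OC)c1C(=O)OCc1ccccc1
F7 | step 6 | benzyl 4-hydroxy-2-methoxy-6-pentylbenzoate | CCCCCc1cc(O)cc(OC)c1C(=O)OCc1ccccc1
F8 | step 8 | lithium 3-methoxyprop-2-ynoate | [Li+].[O-]C(=O)C#COC
F9 | step 11 | benzyl 2-hydroxy-4-[(2-hydroxy-4-methoxy-6-propylbenzoyl)oxy]-6-pentylbenzoate | CCCCCc1cc(OC(=O)c2c(O)cc(OC)cc2CCC)cc(O)c1C(=O)OCc1ccccc1
A1 | alternative 1 | benzyl 4-[(2,4-dihydroxy-6-propylbenzoyl)oxy]-2-hydroxy-6-pentylbenzoate | CCCCCc1cc(OC(=O)c2c(O)cc(O)cc2CCC)cc(O)c1C(=O)OCc1ccccc1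
A2 | alternative 1 | benzyl 2-hydroxy-6-pentyl-4-[(3,5,7-trioxodecanoyl)oxy]benzoate | CCCCCc1cc(OC(=O)CC(=O)CC(=O)CC(=O)CCC)cc(O)c1C(=O)OCc1ccccc1
A3 | alternative 2 | benzyl 4-{[2-(benzyloxy)-4-methoxy-6-propylbenzoyl]oxy}-2-[(tert-butyldimethylsilyl)oxy]-6-pentylbenzoate | CCCCCc1cc(OC(=O)c2c(OCc3ccccc3)cc(OC)cc2CCC)cc(O[Si](C)(C)C(C)(C)C)c1C(=O)OCc1ccccc1
A4 | alternative 2 | 5-[(tert-butyldimethylsilyl)oxy]-3,3-dimethylcyclohexa-1,5-dien-1-yl 2-(benzyloxy)-4-methoxy-6-propylbenzoate | CC1(C)CC(O[Si](C)(C)C(C)(C)C)=CC(OC(=O)c2c(OCc3ccccc3)cc(OC)cc2CCC)=C1
A5 | alternative 2 | benzyl oct-2-ynoate | CCCCCC#CC(=O)OCc1ccccc1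
A6 | alternative 3 | benzyl 2-hydroxy-4-[(2-hydroxy-4-methoxy-6-propylbenzoyl)oxy]-6-pentylbenzoate | CCCCCc1cc(OC(=O)c2c(O)cc(OC)cc2CCC)cc(O)c1C(=O)OCc1ccccc1
A7 | alternative 3 | 1,3-dimethoxy-1-(trimethylsilyloxy)buta-1,3-diene (geometry at the ketene acetal not material) | C=C(OC)C=C(OC)O[Si](C)(C)C
A8 | alternative 3 | benzyl 4-(hex-2-ynoyloxy)-2-hydroxy-6-pentylbenzoate | CCCC#CC(=O)Oc1cc(O)c(C(=O)OCc2ccccc2)c(CCCCC)c1
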